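**Plan**

- Ring B is numbered as a cyclohexa-2,5-dien-1-one: C1 ketone, C2 acetyl, C3 and C5 enols, C4 quaternary, C6 bridge carbon. The retrosynthesis cuts the two C–C bonds of the CH2 bridge (C8 of chromene ring A to CH2, CH2 to C6 of ring B), then C2–C3 and C6–C1 of ring B, and last C4–CH3.
- Enabling feature: C4 of ring B carries methyl, geranyl and the two carbonyl-level ring carbons C3 and C5. It is therefore the α-carbon of methyl 2-geranyl-2-methyl-3-oxobutanoate (ester carbon = C3, ketone carbon = C5, ketone methyl = C6).
- Forward, ring B half: geranylation of methyl acetoacetate, valine enamine, methylation, C-acylation of the methyl ketone with a masked acetoacetyl unit, unmasking, Dieckmann closure of ring B.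
- Forward, ring A half: acylation of phloroglucinol, chromene annulation (pyran ring), Mannich base at C8. The halves are joined last through an ortho-quinone methide.
- Stereochemistry: the only stereocentre (C4 of ring B, R) is set by the L-valine tert-butyl ester auxiliary in the methylation. It is quaternary, and the acetyl group at C2 keeps C3 and C5 different, so it cannot be lost later.

Key step: step 3

Assumption: in toluene with HMPA the electrophile is taken to enter anti to the HMPA-bearing lithium site of the chelate, which for the L-valine auxiliary corresponds to the required R centre; polycarbonyl compounds are drawn in one tautomeric form each.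

**Route**

Step 1
Reactants: 1 methyl 3-oxobutanoate; 2 geranyl bromide
Product: 3 methyl 2-[(2E)-3,7-dimethylocta-2,6-dien-1-yl]-3-oxobutanoate (racemic)
Conditions: 1 (1.5 equiv), K2CO3 (1.5 equiv), acetone, reflux
Reagents that add atoms: none
Why: Acetoacetic ester alkylation, in which the potassium enolate of 1 displaces bromide at the primary allylic carbon of 2 by SN2 with retention of the E alkene, excess 1 limiting dialkylation; the new centre is racemic and is erased in step 2.

Step 2
Reactants: 3 methyl 2-geranyl-3-oxobutanoate; 4 L-valine tert-butyl ester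
Product: 5 methyl (2Z)-3-{[(2S)-1-tert-butoxy-3-methyl-1-oxobutan-2-yl]amino}-2-[(2E)-3,7-dimethylocta-2,6-dien-1-yl]but-2-enoate
Conditions: BF3·OEt2 (cat.), benzene, reflux, Dean–Stark
Reagents that add atoms: none
Why: Acid-catalysed condensation of a β-keto ester with a primary amine under azeotropic water removal gives the conjugated Z enamine, held by the N–H···O=C hydrogen bond to the methyl ester, which removes the racemic α-centre while the valine centre is untouched.

Step 3
Reactants: 5 Z-enamine; 6 iodomethane
Product: 9 methyl (2R)-2-[(2E)-3,7-dimethylocta-2,6-dien-1-yl]-2-methyl-3-oxobutanoate, via N-lithio enamine 7 (not isolated), via C-methylated imine 8 (not isolated)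
Conditions: LiN(iPr)2 (1.1 equiv), toluene, −78 °C; HMPA (1–3 equiv), MeI (3 equiv), −78 to −55 °C; then 1 M aq. HCl, rt
Reagents that add atoms: iodomethane, CI; water, O
Why: LiN(iPr)2 removes the N–H of 5 to give the lithium aza-enolate 7, in which lithium is clamped by the enamine nitrogen, the methyl ester carbonyl and the valine ester carbonyl in two fused chelate rings that hold the N–C3=C2 unit planar. The isopropyl group on the S valine carbon lies on one face of this plane and pushes the remaining lithium site, filled by HMPA, onto the other, so iodomethane should attack C2 by SN2 anti to the lithium-bound HMPA and form the C2–CH3 bond with R configuration in imine 8. The closest known reaction type is the diastereoselective alkylation of lithiated valine tert-butyl ester enamines of α-alkyl β-keto esters, which delivers α,α-dialkyl β-keto esters in either sense depending on the medium. No ring is formed; the step needs C- over N-alkylation, secured by the soft electrophile and the carbon-centred reactivity of the aza-enolate, and facial selectivity, secured by the auxiliary and the additive, while a methyl electrophile excludes allylic transposition. Dilute aqueous HCl then cleaves the imine to ketone 9 without touching either ester, the quaternary centre cannot epimerise, and the auxiliary is recovered from the aqueous phase.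

Step 4
Reactants: 10 ethyl 2-(2-methyl-1,3-dioxolan-2-yl)acetate (fructone)
Product: 11 2-(2-methyl-1,3-dioxolan-2-yl)acetic acid
Conditions: NaOH (1.5 equiv), MeOH/H2O, rt; then cold 1 M HCl to pH 3, 0 °C, immediate extraction
Reagents that add atoms: sodium hydroxide, [Na+].[OH-]
Why: Saponification of an ethyl ester, with the dioxolane stable to hydroxide and to a brief cold acidification.

Step 5
Reactants: 9 methyl (2R)-2-geranyl-2-methyl-3-oxobutanoate; 11 2-(2-methyl-1,3-dioxolan-2-yl)acetic acid
Product: 14 methyl (2R)-2-[(2E)-3,7-dimethylocta-2,6-dien-1-yl]-2-methyl-6-(2-methyl-1,3-dioxolan-2-yl)-3,5-dioxohexanoate, via acyl imidazole 12 (not isolated), via lithium enolate 13 (not isolated)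
Conditions: flask A: 11, 1,1'-carbonyldiimidazole (1.05 equiv), THF, rt; flask B: 9, LiN(SiMe3)2 (3.3 equiv), THF, −78 °C; A into B, −78 to 0 °C; aq. NH4Cl
Reagents that add atoms: none
Why: Claisen-type C-acylation of a kinetic lithium enolate by an acyl imidazole, in which 9 can be deprotonated only at the acetyl methyl group because its other α-carbon is quaternary, enolate 13 attacks the activated carbonyl of 12, and the extra base takes up the imidazole N–H and the acidic diketone product; the ketal keeps the third carbonyl silent and the quaternary centre is not involved.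

Step 6
Reactants: 14 ketal-protected diketo ester
Product: 15 methyl (2R)-2-[(2E)-3,7-dimethylocta-2,6-dien-1-yl]-2-methyl-3,5,7-trioxooctanoate
Conditions: 1 M aq. HCl/THF (1:4), 0 °C to rt; used crude
Reagents that add atoms: water, O
Why: Acid-catalysed hydrolysis of a dioxolane β to a carbonyl group proceeds under mild aqueous conditions that leave the methyl ester and the trisubstituted alkenes alone, and the triketone is carried on at once to avoid dehydration to a 4-pyranone.

Step 7
Reactants: 15 triketo ester
Product: 16 (4R)-2-acetyl-4-[(2E)-3,7-dimethylocta-2,6-dien-1-yl]-3,5-dihydroxy-4-methylcyclohexa-2,5-dien-1-one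
Conditions: NaOMe (4 equiv), MeOH, 0 °C to reflux; then 1 M HCl, 0 °C
Reagents that add atoms: none
Why: Dieckmann (intramolecular Claisen) condensation in which the carbanion at C6 of the octanoate, flanked by two carbonyls, attacks the ester carbon in a 6-exo-trig closure with loss of methoxide and the product is drained as its stable enolate; the quaternary centre is untouched and stays stereogenic because the acetyl group differentiates its two ring neighbours.

Step 8
Reactants: 17 phloroglucinol; 18 butanoyl chloride
Product: 19 1-(2,4,6-trihydroxyphenyl)butan-1-one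
Conditions: AlCl3 (3.5 equiv), PhNO2/CH2Cl2, 0 °C to 50 °C; then ice/aq. HCl
Reagents that add atoms: none
Why: Friedel–Crafts acylation of the electron-rich phloroglucinol ring, limited to monoacylation because the first chelated acyl group deactivates the ring.

Step 9
Reactants: 19 1-(2,4,6-trihydroxyphenyl)butan-1-one; 20 3-methylbut-2-enal
Product: 21 1-(5,7-dihydroxy-2,2-dimethyl-2H-chromen-6-yl)butan-1-one
Conditions: 20 (1.1 equiv), ethylenediammonium diacetate (10 mol%), toluene, reflux
Reagents that add atoms: none
Why: Chromene annulation of a phenol by an enal (condensation at the free ring carbon, then oxa-6π electrocyclisation of the dienone), with closure expected through the 4-hydroxyl, which unlike the 2-hydroxyl is not hydrogen-bonded to the ketone, so the acyl group ends at C6 between two free hydroxyls.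

Step 10
Reactants: 21 1-(5,7-dihydroxy-2,2-dimethyl-2H-chromen-6-yl)butan-1-one
Product: 22 1-{8-[(dimethylamino)methyl]-5,7-dihydroxy-2,2-dimethyl-2H-chromen-6-yl}butan-1-one
Conditions: 37% aq. HCHO (1.1 equiv), 40% aq. Me2NH (1.2 equiv), EtOH, 0 °C to rt
Reagents that add atoms: formaldehyde, C=O; dimethylamine, CNC
Why: Phenolic Mannich reaction in which the iminium ion attacks C8, the only unsubstituted and doubly oxygen-activated position of ring A.

Step 11
Reactants: 22 Mannich base of ring A; 16 ring B trione
Product: 24 (4R)-2-acetyl-6-[(6-butanoyl-5,7-dihydroxy-2,2-dimethyl-2H-chromen-8-yl)methyl]-4-[(2E)-3,7-dimethylocta-2,6-dien-1-yl]-3,5-dihydroxy-4-methylcyclohexa-2,5-dien-1-one (CNP0203748.1), via ortho-quinone methide 23 (not isolated)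
Conditions: 16 (1.1 equiv), 1,4-dioxane, 100 °C, N2 sweep
Reagents that add atoms: none
Why: Thermal loss of dimethylamine from the ortho-hydroxybenzylamine, helped by proton transfer from the acidic trione, gives ortho-quinone methide 23, which is captured in a Michael addition by C6 of 16, the only unsubstituted carbon between two carbonyls, and rearomatisation leaves the methylene bridge with the quaternary centre untouched.

**Compound list**

1 | methyl 3-oxobutanoate | COC(=O)CC(C)=O | starting material
2 | geranyl bromide, (2E)-1-bromo-3,7-dimethylocta-2,6-diene | BrC/C=C(\C)CCC=C(C)C | starting material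
3 | methyl 2-[(2E)-3,7-dimethylocta-2,6-dien-1-yl]-3-oxobutanoate (racemic) | CC(=O)C(C/C=C(\C)CCC=C(C)C)C(=O)OC | intermediate
4 | L-valine tert-butyl ester | CC(C)[C@H](N)C(=O)OC(C)(C)C | starting material
5 | methyl (2Z)-3-{[(2S)-1-tert-butoxy-3-methyl-1-oxobutan-2-yl]amino}-2-[(2E)-3,7-dimethylocta-2,6-dien-1-yl]but-2-enoate | C/C(N[C@@H](C(C)C)C(=O)OC(C)(C)C)=C(/C(=O)OC)C/C=C(\C)CCC=C(C)C | intermediate
6 | iodomethane | CI | starting material
7 | N-lithio derivative of 5 (lithium aza-enolate) | C/C(N([Li])[C@@H](C(C)C)C(=O)OC(C)(C)C)=C(/C(=O)OC)C/C=C(\C)CCC=C(C)C | intermediate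
8 | methyl (2R)-3-{[(2S)-1-tert-butoxy-3-methyl-1-oxobutan-2-yl]imino}-2-[(2E)-3,7-dimethylocta-2,6-dien-1-yl]-2-methylbutanoate | CC(=N[C@@H](C(C)C)C(=O)OC(C)(C)C)[C@@](C)(C/C=C(\C)CCC=C(C)C)C(=O)OC | intermediate
9 | methyl (2R)-2-[(2E)-3,7-dimethylocta-2,6-dien-1-yl]-2-methyl-3-oxobutanoate | CC(=O)[C@@](C)(C/C=C(\C)CCC=C(C)C)C(=O)OC | intermediate
10 | ethyl 2-(2-methyl-1,3-dioxolan-2-yl)acetate (fructone) | CCOC(=O)CC1(C)OCCO1 | starting material
11 | 2-(2-methyl-1,3-dioxolan-2-yl)acetic acid | OC(=O)CC1(C)OCCO1 | intermediate
12 | 1-(1H-imidazol-1-yl)-2-(2-methyl-1,3-dioxolan-2-yl)ethan-1-one | O=C(CC1(C)OCCO1)n1ccnc1 | intermediate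
13 | lithium enolate of 9 at the acetyl methyl group | [Li]OC(=C)[C@@](C)(C/C=C(\C)CCC=C(C)C)C(=O)OC | intermediate
14 | methyl (2R)-2-[(2E)-3,7-dimethylocta-2,6-dien-1-yl]-2-methyl-6-(2-methyl-1,3-dioxolan-2-yl)-3,5-dioxohexanoate | CC1(CC(=O)CC(=O)[C@@](C)(C/C=C(\C)CCC=C(C)C)C(=O)OC)OCCO1 | intermediate
15 | methyl (2R)-2-[(2E)-3,7-dimethylocta-2,6-dien-1-yl]-2-methyl-3,5,7-trioxooctanoate | CC(=O)CC(=O)CC(=O)[C@@](C)(C/C=C(\C)CCC=C(C)C)C(=O)OC | intermediate
16 | (4R)-2-acetyl-4-[(2E)-3,7-dimethylocta-2,6-dien-1-yl]-3,5-dihydroxy-4-methylcyclohexa-2,5-dien-1-one | O=C1C=C(O)[C@@](C)(C/C=C(\C)CCC=C(C)C)C(O)=C1C(C)=O | intermediate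
17 | phloroglucinol | Oc1cc(O)cc(O)c1 | starting material
18 | butanoyl chloride | CCCC(Cl)=O | starting material
19 | 1-(2,4,6-trihydroxyphenyl)butan-1-one | CCCC(=O)c1c(O)cc(O)cc1O | intermediate
20 | 3-methylbut-2-enal | CC(C)=CC=O | starting material
21 | 1-(5,7-dihydroxy-2,2-dimethyl-2H-chromen-6-yl)butan-1-one | CCCC(=O)c1c(O)c2C=CC(C)(C)Oc2cc1O | intermediate
22 | 1-{8-[(dimethylamino)methyl]-5,7-dihydroxy-2,2-dimethyl-2H-chromen-6-yl}butan-1-one | CCCC(=O)c1c(O)c2C=CC(C)(C)Oc2c(CN(C)C)c1O | intermediate
23 | 6-butanoyl-5-hydroxy-2,2-dimethyl-8-methylidene-2H-chromen-7(8H)-one (ortho-quinone methide) | CCCC(=O)C1=C(O)C2=C(OC(C)(C)C=C2)C(=C)C1=O | intermediate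
24 | (4R)-2-acetyl-6-[(6-butanoyl-5,7-dihydroxy-2,2-dimethyl-2H-chromen-8-yl)methyl]-4-[(2E)-3,7-dimethylocta-2,6-dien-1-yl]-3,5-dihydroxy-4-methylcyclohexa-2,5-dien-1-one (CNP0203748.1) | CCCC(=O)c1c(O)c2c(c(CC3=C(O)[C@@](C)(C/C=C(\C)CCC=C(C)C)C(O)=C(C(C)=O)C3=O)c1O)OC(C)(C)C=C2 | target

**Count**

Total steps: 11. Longest linear sequence: 7 steps (steps 1, 2, 3, 5, 6, 7, 11).

**Steps most likely to fail**

1. Step 7 (ring B closure). The terminal methyl ketone may close by aldol addition onto the C3 carbonyl and aromatise to a resorcinol, or the hindered ester may react too slowly so that cleavage next to the quaternary carbon takes over. Fallback, from 14 back to 16: the ring is closed before the acetyl group is unmasked, so no aldol partner exists. Compound 14 is treated with LiN(iPr)2 (2.5 equiv, THF, −78 to 0 °C) to form the β-diketone dianion. Its terminal carbanion acylates the ester intramolecularly (the known terminal acylation of β-diketone dianions by esters). This gives (4R)-4-[(2E)-3,7-dimethylocta-2,6-dien-1-yl]-3,5-dihydroxy-4-methyl-2-(2-methyl-1,3-dioxolan-2-yl)cyclohexa-2,5-dien-1-one F1. Dilute aqueous HCl in THF then removes the dioxolane and gives 16.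

2. Step 5 (acetoacetyl transfer). Proton transfer from the acyl imidazole to the enolate, or O-acylation, may outrun C–C bond formation. Fallback, from 9 back to 14: the acylation is replaced by an aldol addition and an oxidation. Fructone 10 is reduced with iBu2AlH (CH2Cl2, −78 °C) to 2-(2-methyl-1,3-dioxolan-2-yl)acetaldehyde F2. The lithium enolate 13 (from 9 with LiN(iPr)2, THF, −78 °C) adds to it, since carbonyl addition to an aldehyde is faster than proton transfer. The product is methyl (2R)-2-[(2E)-3,7-dimethylocta-2,6-dien-1-yl]-5-hydroxy-2-methyl-6-(2-methyl-1,3-dioxolan-2-yl)-3-oxohexanoate F3, a mixture of carbinol epimers that does not matter. Dess–Martin periodinane (NaHCO3, CH2Cl2) oxidises the β-hydroxy ketone to 14.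

3. Step 3 (key methylation). Facial control may be poor because the small electrophile discriminates weakly between the two faces of the chelate, the sense may be opposite to the one assumed, or N-methylation may compete. Fallback, from geranyl bromide 2 back to 9: the order of the two alkylations is exchanged, so the larger electrophile makes the stereo-defining bond. Commercial methyl 2-methyl-3-oxobutanoate (COC(=O)C(C)C(C)=O) is condensed with D-valine tert-butyl ester (CC(C)[C@@H](N)C(=O)OC(C)(C)C) under the conditions of step 2. This gives methyl (2Z)-3-{[(2R)-1-tert-butoxy-3-methyl-1-oxobutan-2-yl]amino}-2-methylbut-2-enoate F4. Lithiation with LiN(iPr)2 in toluene/HMPA and SN2 alkylation with 2 at its primary carbon, anti to the HMPA-bearing lithium site of the mirror-image chelate, gives methyl (2R)-3-{[(2R)-1-tert-butoxy-3-methyl-1-oxobutan-2-yl]imino}-2-[(2E)-3,7-dimethylocta-2,6-dien-1-yl]-2-methylbutanoate F5. Exchanging the resident and incoming groups and inverting the auxiliary together lead to the same R centre. Dilute aqueous HCl gives 9.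

**Further compounds**

F1 | step 7 | (4R)-4-[(2E)-3,7-dimethylocta-2,6-dien-1-yl]-3,5-dihydroxy-4-methyl-2-(2-methyl-1,3-dioxolan-2-yl)cyclohexa-2,5-dien-1-one | O=C1C=C(O)[C@@](C)(C/C=C(\C)CCC=C(C)C)C(O)=C1C2(C)OCCO2
F2 | step 5 | 2-(2-methyl-1,3-dioxolan-2-yl)acetaldehyde | CC1(CC=O)OCCO1
F3 | step 5 | methyl (2R)-2-[(2E)-3,7-dimethylocta-2,6-dien-1-yl]-5-hydroxy-2-methyl-6-(2-methyl-1,3-dioxolan-2-yl)-3-oxohexanoate (C5 epimers) | CC1(CC(O)CC(=O)[C@@](C)(C/C=C(\C)CCC=C(C)C)C(=O)OC)OCCO1
F4 | step 3 | methyl (2Z)-3-{[(2R)-1-tert-butoxy-3-methyl-1-oxobutan-2-yl]amino}-2-methylbut-2-enoate | C/C(N[C@H](C(C)C)C(=O)OC(C)(C)C)=C(/C(=O)OC)C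
F5 | step 3 | methyl (2R)-3-{[(2R)-1-tert-butoxy-3-methyl-1-oxobutan-2-yl]imino}-2-[(2E)-3,7-dimethylocta-2,6-dien-1-yl]-2-methylbutanoate | CC(=N[C@H](C(C)C)C(=O)OC(C)(C)C)[C@@](C)(C/C=C(\C)CCC=C(C)C)C(=O)OC
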